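In a one-step world there is one clock, and the way a charge goes in has nothing to act on; I took that as the zero of my scale and asked what second clock these flasks add.

    substrate + free catalyst → free catalyst + intermediate (k1 = 41000 /M/min, Ea1 = 38.0 kJ/mol)
    partner + second catalyst + intermediate → second catalyst + target (k2 = 1400 /M²/min, Ea2 = 41.0 kJ/mol)
    free catalyst + target → free catalyst + over-reaction product (k3 = 18000 /M/min, Ea3 = 36.0 kJ/mol)
    (constants at 50 °C)

common to all: free catalyst 25 µM; second catalyst 0.25 mM; time 4.0 h
- north: substrate 0.050 M (fed, over 3.0 h); partner 0.100 M; the addition at 30 °C, then warmed to 50 °C; the feed brings no volume worth counting
- south: substrate 0.050 M; partner 0.100 M; everything together at the start; temperature 50 °C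
- west: substrate 0.050 M; partner 0.100 M (fed, over 3.0 h); all else is in the flask from the start; the feed brings no volume worth counting; temperature 50 °C
- north-east: substrate 0.050 M (in portions, 3, over 3.0 h); partner 0.100 M; first portion at the start, last at 3.0 h; temperature 50 °C

- at 50 °C the constants are as listed, elsewhere as the activation energies make them

- the flask that comes out highest in amount of over-reaction product, in percent of the substrate charged; "all alike" if 1.5 percentage points covers them all (north / south / west / north-east / all alike)
- amount of over-reaction product at the end, in percent of the substrate charged, north
- amount of over-reaction product at the end, in percent of the substrate charged, south
- amount of over-reaction product at the end, in percent of the substrate charged, west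
- amount of over-reaction product at the end, in percent of the substrate charged, north-east

At 50 °C, with free catalyst as charged, substrate had a half-life of 0.676 min by step 1 and target one of 1.54 min by step 3. I called h the clearing half-life, the pseudo-first-order half-life of intermediate in step 2 with partner and second catalyst as charged, and it came to 0.330 h. That was far longer than the other two, so I took step 2 as the rate-limiting step and set them aside. The second time was w, what remains after the last substrate is in, 1.00 h in north and north-east.

Partner was charged at twice the substrate, so substrate is the limiting reagent. In south and north-east, which run at 50 °C with partner in the flask from the start, partner stays at or above 0.0500 M, so h in those two flasks stretches to 0.660 h at most. In north-east, the last third had w/h between 1.52 and 3.03, so I expected 4.08% to 11.7% of the substrate charged to stand as intermediate at the end. South had the whole 4.0 h, and at that longest h I reckoned 98.5% over-reaction product. North has the same w, but its feed runs at 30 °C, where step 2 is slower, so I placed it under north-east. West I placed between, without a figure.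

The forecast named south, with 87.4% for north, 99.2% for south, 95.4% for west and 89.1% for north-east, on the ground that “the yield of over-product simply tracks how far the slow partner step has run”. My reckoning gave a range and one estimate, not those figures.

The flasks gave 87.0% for north, 99.2% for south, 94.9% for west and 88.9% for north-east, so south came out highest. North held 44.6% as intermediate at 3.00 h and 12.4% at 4.00 h, while its partner went from 73.0% to 56.2%. At the mean of those two partner readings, h becomes 0.511 h, and w then leaves 11.5%. A neighbour of north with 4.2 × 10⁻⁴ M of second catalyst has h of 0.196 h, and it ended with 4.50% as intermediate and 95.2% as over-reaction product.

The constants used here stand for no real mixture; the rest is arithmetic.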